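(Readings and results were computed for an exercise; the scatter is artificial.)

A small charge of free monomer kept a larger share of it free in Friday's flask than in Wednesday's. After 5.00 min, Friday's flask, charged with 0.23 M of free monomer, still held 0.123 M, while Wednesday's, charged with 0.45 M, held 0.164 M.

all flasks: pre-initiator 20 mM
- Friday's: free monomer 0.23 M; run made earlier
- Tuesday's: free monomer 0.31 M; run made earlier
- Wednesday's: free monomer 0.45 M; run made earlier
- zeta: free monomer 0.40 M; time 5.0 min
- gamma: free monomer 0.20 M; time 5.0 min

| run | time / min | monomer in chains / % | free monomer / % |
|---|---|---|---|
| Friday's | 0.667 | 2.1 | 99.0 |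
| Friday's | 2.00 | 14.6 | 85.7 |
| Friday's | 3.00 | 28.1 | 72.5 |
| Friday's | 5.00 | 46.4 | 53.4 |
| Tuesday's | 0.417 | 0.8 | 98.8 |
| Tuesday's | 1.00 | 4.9 | 96.1 |
| Tuesday's | 2.00 | 19.1 | 82.3 |
| Tuesday's | 5.00 | 56.2 | 44.4 |
| Wednesday's | 1.33 | 11.2 | 90.2 |
| Wednesday's | 2.50 | 30.7 | 70.0 |
| Wednesday's | 4.00 | 53.9 | 46.2 |
| Wednesday's | 5.00 | 65.1 | 36.4 |

(readings scatter by 0.5 percentage points)

- the average divides the monomer in chains by the number of chains begun, living and dead together
- steps thought possible: monomer in chains + living end -> free monomer + living end; pre-initiator -> initiator; free monomer + initiator -> living end + monomer in chains; free monomer + living end -> monomer in chains + living end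
- the earlier runs do not show the number of chains; that part of a forecast is a guess

1. which of the two ends with the longer chains by the average number of monomer units in a chain (chains begun, living or dead) ("neither" if they lie within 10 %) (zeta / gamma / neither)
2. average number of monomer units in a chain (chains begun, living or dead) at the end, zeta
3. average number of monomer units in a chain (chains begun, living or dead) at the end, gamma

My reckoning takes addition and loss at living ends as heading for a balance. With equal pre-initiator, I assume that each flask keeps the same fraction of its excess over that balance at a given time:

fraction kept = (0.164 M − 0.123 M) / (0.45 M − 0.23 M) = 0.186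

floor = (0.123 M − 0.186 × 0.23 M) / (1 − 0.186) = 0.0983 M

The floor is the free monomer at which addition to living ends and loss from chains balance, the equilibrium monomer concentration. Tuesday's run, not used here, tests it: the reckoning gives 0.138 M, and the reading is 0.138 M.

monomer in chains, zeta: 0.246 M

monomer in chains, gamma: 0.0828 M

Over the whole 20 mM of pre-initiator, these give 12.3 and 4.14, but that count is the weak link. I assume that the excess of free monomer over the floor falls at a rate proportional to the living ends. In Wednesday's readings, the logarithm of the starting excess over the present excess grows by a factor of 3.47 from 2.50 min to 5.00 min. A count of chains begun that follows first-order decay of pre-initiator with a trial time constant of 5.00 min, summed over time, grows by 3.45, so I take that clock: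

chains begun = 12.6 mM

length: zeta 19.4, gamma 6.55

The forecast says zeta, with 13 (11.5 to 18) for zeta and 4.7 (4 to 7) for gamma, both shorter than my lengths: “The chain count is a guess: nearly all 20 mM, perhaps 17–19 mM.”

The simulation gives zeta, with 19.8 for zeta and 6.72 for gamma.

    monomer in chains + living end → free monomer + living end, rate k1*[living end] as long as [monomer in chains] is above zero (k = 0.0819 s⁻¹)
    pre-initiator → initiator (k = 0.00359 s⁻¹)
    free monomer + initiator → living end + monomer in chains (k = 0.208 M⁻¹ s⁻¹)
    free monomer + living end → monomer in chains + living end, rate k4*[living end]*[free monomer] (k = 0.797 M⁻¹ s⁻¹)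

The forecast and the flask part on the count: zeta at 5.00 min holds 0.0124 M of living ends, with 34.1 % of its pre-initiator charge left. In gamma at 5.00 min, monomer in chains is made 1.18 times faster than it is used up, each step taken net, with 0.119 M of free monomer, 0.0207 M above the floor. For the neighbour of gamma charged with 0.50 M, the floor, the fraction kept and 12.6 mM of chains give 26.0 units, and that flask ends at 26.3.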